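**Retrosynthetic overview**

- The target is a 2-bromo-5-alkylidenecyclopent-2-enone (ring C8–C12). The strategy rests on the C8–C12 ring bond, which is flanked by the tertiary C12 carbinol and the exocyclic 7Z C7=C8 alkene; this bond and the C9–C10 bond are cut together.
- The ring is formed once, in the key step. A lithiated (aR)-allenyl MOM ether (C1–C9) adds to an (E)-β-PMB-oxy enal (C10–C20), forming C9–C10. Anhydrous trifluoroacetylation then ionises the carbinolate, and conrotatory 4π closure of the cation forms C8–C12 (aqueous acid would hydrolyse the enol ether instead).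
- The enal comes from propargyl alcohol, 1-bromopent-2-yne and 4-methoxybenzyl alcohol. The allene comes from 2-deoxy-L-ribose (C5 and C6) through a propargylic MOM ether.
- End game: Br is placed on C10 by nucleophilic epoxidation, bromide opening and dehydration, because Br2 would add to the skipped diene. Then both PMB ethers are removed, C1 is oxidised and esterified, and the silyl ethers are cleaved.

Key step: step 17

Remark: prostanoid numbering (C1 = ester carbon, ring C8–C12) is used for all intermediates; TBS = tert-butyldimethylsilyl, PMB = 4-methoxybenzyl, MOM = methoxymethyl; the descriptor aR refers to the C7=C8=C9 allene axis; 2-deoxy-L-ribose is taken as commercially available.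

**Route**

Step 1
Reactants: 1 propargyl alcohol; 2 1-bromopent-2-yne
Product: 3 octa-2,5-diyn-1-ol
Conditions: CuI (10 mol%), NaI (10 mol%), K2CO3, DMF, rt
Reagents that add atoms: none
Why: Copper-acetylide propargylation of a terminal alkyne (the standard skipped-diyne coupling) joins C13–C15 to C16–C20 without protecting the alcohol.

Step 2
Reactants: 3 octa-2,5-diyn-1-ol
Product: 4 (2Z,5Z)-octa-2,5-dien-1-ol
Conditions: H2 (1 atm), Ni2B from Ni(OAc)2·4H2O/NaBH4, ethylenediamine, EtOH, rt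
Reagents that add atoms: none
Why: cis-Selective semihydrogenation of both alkynes on amine-poisoned nickel boride should give the Z,Z skipped diene without over-reduction or double-bond migration.

Step 3
Reactants: 4 (2Z,5Z)-octa-2,5-dien-1-ol
Product: 5 (2Z,5Z)-1-bromoocta-2,5-diene
Conditions: CBr4, PPh3, CH2Cl2, –20 °C
Reagents that add atoms: carbon tetrabromide, BrC(Br)(Br)Br
Why: Appel bromination under neutral conditions converts the allylic alcohol to the bromide without allylic transposition or Z to E isomerisation.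

Step 4
Reactants: 5 (2Z,5Z)-1-bromoocta-2,5-diene; 1 propargyl alcohol
Product: 6 (5Z,8Z)-undeca-5,8-dien-2-yn-1-ol
Conditions: CuI (10 mol%), NaI (10 mol%), K2CO3, DMF, rt
Reagents that add atoms: none
Why: Copper-acetylide allylation of the terminal alkyne (SN2 at the primary allylic carbon) builds the skipped enyne C10–C20 and leaves both Z alkenes untouched.

Step 5
Reactants: 6 (5Z,8Z)-undeca-5,8-dien-2-yn-1-ol
Product: 7 (5Z,8Z)-undeca-5,8-dien-2-ynal
Conditions: Dess–Martin periodinane, NaHCO3, CH2Cl2, 0 °C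
Reagents that add atoms: none
Why: Buffered Dess–Martin oxidation of the propargylic alcohol gives the base-sensitive ynal without touching the skipped diene.

Step 6
Reactants: 7 (5Z,8Z)-undeca-5,8-dien-2-ynal; 8 4-methoxybenzyl alcohol
Product: 9 (2E,5Z,8Z)-3-(PMB-oxy)undeca-2,5,8-trienal
Conditions: PMe3 (10 mol%), CH2Cl2, –20 → 0 °C
Reagents that add atoms: none
Why: Phosphine-catalysed oxa-Michael addition of the alcohol to the alkynal gives the β-alkoxy enal, reversible phosphine addition equilibrates it to the E isomer (ether oxygen trans to CHO, C13 cis), and the cold, near-neutral medium should spare the doubly activated C13 methylene.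

Step 7
Reactants: 10 2-deoxy-L-ribose
Product: 11 methyl (2E,5R,6S)-5,6,7-trihydroxyhept-2-enoate
Conditions: Ph3P=CHCO2Me, THF, reflux
Reagents that add atoms: methyl (triphenylphosphoranylidene)acetate, COC(=O)C=P(c1ccccc1)(c1ccccc1)c1ccccc1
Why: Wittig olefination of the lactol through its open-chain aldehyde with a stabilised ylide adds C1–C2 as the E enoate and leaves the two sugar stereocentres (future C5 and C6) untouched.

Step 8
Reactants: 11 methyl (2E,5R,6S)-5,6,7-trihydroxyhept-2-enoate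
Product: 12 methyl (2E,5R,6S)-5,6,7-tris(TBS-oxy)hept-2-enoate
Conditions: TBSOTf, 2,6-lutidine, CH2Cl2, –40 → 0 °C
Reagents that add atoms: tert-butyldimethylsilyl triflate, CC(C)(C)[Si](C)(C)OS(=O)(=O)C(F)(F)F
Why: Exhaustive silylation with the silyl triflate protects all three hydroxyls before any of them can add to the enoate or, later, lactonise.

Step 9
Reactants: 12 methyl (2E,5R,6S)-5,6,7-tris(TBS-oxy)hept-2-enoate
Product: 13 methyl (5R,6S)-5,6,7-tris(TBS-oxy)heptanoate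
Conditions: H2 (1 atm), Pd/C, EtOAc, rt
Reagents that add atoms: none
Why: Heterogeneous hydrogenation saturates the conjugated alkene, and the silyl ethers are stable in the aprotic solvent.

Step 10
Reactants: 13 methyl (5R,6S)-5,6,7-tris(TBS-oxy)heptanoate
Product: 14 (5R,6S)-5,6,7-tris(TBS-oxy)heptan-1-ol
Conditions: i-Bu2AlH, CH2Cl2, –78 → 0 °C
Reagents that add atoms: none
Why: Hydride reduction of the ester gives the primary C1 alcohol.

Step 11
Reactants: 14 (5R,6S)-5,6,7-tris(TBS-oxy)heptan-1-ol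
Product: 15 (5R,6S)-5,6,7-tris(TBS-oxy)heptyl 4-methoxybenzyl ether
Conditions: NaH, 4-methoxybenzyl chloride, Bu4NI (cat.), THF/DMF, 0 °C → rt
Reagents that add atoms: 4-methoxybenzyl chloride, COc1ccc(CCl)cc1
Why: Williamson etherification masks C1 as a PMB ether, because an ester would not survive the organolithium of step 17.

Step 12
Reactants: 15 (5R,6S)-5,6,7-tris(TBS-oxy)heptyl 4-methoxybenzyl ether
Product: 16 (2S,3R)-2,3-bis(TBS-oxy)-7-(PMB-oxy)heptan-1-ol
Conditions: HF·pyridine, pyridine, THF, 0 °C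
Reagents that add atoms: none
Why: Under buffered HF the primary silyl ether is cleaved much faster than the two hindered secondary ones.

Step 13
Reactants: 16 (2S,3R)-2,3-bis(TBS-oxy)-7-(PMB-oxy)heptan-1-ol
Product: 17 (2R,3R)-2,3-bis(TBS-oxy)-7-(PMB-oxy)heptanal
Conditions: Dess–Martin periodinane, NaHCO3, CH2Cl2, 0 °C
Reagents that add atoms: none
Why: Mild buffered oxidation gives the α-silyloxy aldehyde (C7) without epimerising C6; the descriptor changes only through CIP priorities.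

Step 14
Reactants: 17 (2R,3R)-2,3-bis(TBS-oxy)-7-(PMB-oxy)heptanal
Product: 18 (3S,4R)-3,4-bis(TBS-oxy)-8-(PMB-oxy)oct-1-yne
Conditions: dimethyl (1-diazo-2-oxopropyl)phosphonate, K2CO3, MeOH, 0 °C → rt
Reagents that add atoms: dimethyl (1-diazo-2-oxopropyl)phosphonate, COP(=O)(OC)C(=[N+]=[N-])C(C)=O
Why: Seyferth–Gilbert homologation in the Ohira–Bestmann form turns CHO into C≡CH (C7≡C8) under conditions mild enough to keep the α-stereocentre.

Step 15
Reactants: 18 (3S,4R)-3,4-bis(TBS-oxy)-8-(PMB-oxy)oct-1-yne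
Product: 21 (4S,5R)-4,5-bis(TBS-oxy)-1-(methoxymethoxy)-9-(PMB-oxy)non-2-yne, via lithium acetylide 19 (not isolated), via lithium alkoxide 20 (not isolated)
Conditions: n-BuLi, THF, –78 °C; (CH2O)n, –78 °C → rt; then MOMCl, DMPU, 0 °C → rt
Reagents that add atoms: paraformaldehyde (as formaldehyde), C=O; chloromethyl methyl ether, COCCl
Why: Acetylide hydroxymethylation adds C9, and O-alkylation of the resulting lithium alkoxide in the same flask gives the propargylic MOM ether.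

Step 16
Reactants: 21 (4S,5R)-4,5-bis(TBS-oxy)-1-(methoxymethoxy)-9-(PMB-oxy)non-2-yne
Product: 22 (aR,4S,5R)-4,5-bis(TBS-oxy)-1-(methoxymethoxy)-9-(PMB-oxy)nona-1,2-diene
Conditions: KOtBu (0.3 equiv), 18-crown-6 (cat.), THF, 0 °C; chromatography on Et3N-deactivated silica
Reagents that add atoms: none
Why: Base-catalysed propargyl-to-allenyl ether isomerisation (deprotonation at C9, reprotonation at C7) should give both allene axes as diastereomers because of C5 and C6, so the aR isomer 22 can be isolated by chromatography and the remaining fractions returned to the same base for re-equilibration.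

Step 17
Reactants: 22 (aR,4S,5R)-4,5-bis(TBS-oxy)-1-(methoxymethoxy)-9-(PMB-oxy)nona-1,2-diene; 9 (2E,5Z,8Z)-3-(PMB-oxy)undeca-2,5,8-trienal
Product: 26 (4R,5Z)-5-[(2S,3R)-2,3-bis(TBS-oxy)-7-(PMB-oxy)heptylidene]-4-(PMB-oxy)-4-[(2Z,5Z)-octa-2,5-dien-1-yl]cyclopent-2-en-1-one, via 1-lithioallene 23 (not isolated), via lithium carbinolate 24 (not isolated), via carbinol trifluoroacetate 25 (not isolated)
Conditions: n-BuLi, THF, –78 °C; 9, –78 °C; then (CF3CO)2O, 2,6-lutidine, CH2Cl2, –78 → –20 °C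
Reagents that add atoms: none
Why: Proposed new method: the closest known reactions are the Tius cationic cyclopentannelation of α-lithiated allenyl MOM ethers with enones (carbinol ionised by trifluoroacetic anhydride/2,6-lutidine) and the Piancatelli 4π closure onto an oxygen-bearing cation terminus, but a β-alkoxy enal and the one-flask trifluoroacetylation have not been shown in the allenyl-ether version. Lithioallene 23 adds 1,2 to the aldehyde of 9 (C9–C10), O-trifluoroacetylation of 24 under strictly anhydrous conditions gives 25, and 25 ionises at –78 °C to the alkoxy-stabilised pentadienyl cation C12=C11–C10(+)–C9(OMOM)=C8 (with water the γ-oxygenated enol ether would instead hydrolyse to the transposed enone). The single new ring, the cyclopentenone, closes at C8–C12 by thermal conrotatory 4π electrocyclisation, a polarised closure of the nucleophilic enol-ether carbon C8 onto the oxocarbenium-like C12, after which the C9 oxocarbenium loses its MOM group to trifluoroacetate and becomes the ketone. The only new stereocentre, C12, is set by axis-to-centre chirality transfer: C12 bonds to the face of C8 opposite the C6 substituent of the aR allene, which fixes the sense of conrotation, and with the E enol ether holding C13 inside and the PMB ether outside this gives 12R. The same trajectory turns H-7 toward C12 and C6 toward C9, which is the 7Z alkylidene. The step needs 1,2- over 1,4-addition (hard organolithium at –78 °C), closure faster than rotation about C11–C12 or loss of the PMB cation (low temperature, buffered non-nucleophilic medium), and an intact allene axis (C7–H is never deprotonated).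

Step 18
Reactants: 26 (4R,5Z)-5-[(2S,3R)-2,3-bis(TBS-oxy)-7-(PMB-oxy)heptylidene]-4-(PMB-oxy)-4-[(2Z,5Z)-octa-2,5-dien-1-yl]cyclopent-2-en-1-one
Product: 27 epoxy ketone (10,11-epoxide of 26; either epoxide face; C12 arrangement unchanged)
Conditions: t-BuOOH, DBU, CH2Cl2, 0 °C
Reagents that add atoms: tert-butyl hydroperoxide, CC(C)(C)OO
Why: Nucleophilic Weitz–Scheffer-type epoxidation attacks only electron-poor alkenes, so the skipped diene is spared, and the unsubstituted endocyclic C11 should be more accessible than the branched exocyclic C7; the face of attack does not matter because C10 and C11 become sp2 again.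

Step 19
Reactants: 27 epoxy ketone (10,11-epoxide of 26)
Product: 28 bromohydrin (10-bromo-11-hydroxy ketone from 27; trans)
Conditions: LiBr, AcOH, THF, rt
Reagents that add atoms: lithium bromide, [Li+].[Br-]
Why: Acid-assisted opening of the α,β-epoxy ketone by bromide should occur by SN2 at the carbonyl-activated C10 (C11 is neopentyl-like) under conditions that silyl and PMB ethers tolerate.

Step 20
Reactants: 28 bromohydrin (10-bromo-11-hydroxy ketone)
Product: 30 (4R,5Z)-2-bromo-5-[(2S,3R)-2,3-bis(TBS-oxy)-7-(PMB-oxy)heptylidene]-4-(PMB-oxy)-4-[(2Z,5Z)-octa-2,5-dien-1-yl]cyclopent-2-en-1-one, via mesylate 29 (not isolated)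
Conditions: MsCl, Et3N, CH2Cl2, 0 °C → rt
Reagents that add atoms: none
Why: Mesylation of the β-hydroxyl followed by E1cB loss of methanesulfonate across C10–C11 (C10–H is acidified by carbonyl and bromine, C12 has no hydrogen) gives the 2-bromo enone.

Step 21
Reactants: 30 (4R,5Z)-2-bromo-5-[(2S,3R)-2,3-bis(TBS-oxy)-7-(PMB-oxy)heptylidene]-4-(PMB-oxy)-4-[(2Z,5Z)-octa-2,5-dien-1-yl]cyclopent-2-en-1-one
Product: 31 (4R,5Z)-2-bromo-5-[(2S,3R)-2,3-bis(TBS-oxy)-7-hydroxyheptylidene]-4-hydroxy-4-[(2Z,5Z)-octa-2,5-dien-1-yl]cyclopent-2-en-1-one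
Conditions: DDQ, CH2Cl2/pH 7 buffer, 0 °C → rt
Reagents that add atoms: none
Why: Oxidative cleavage of both PMB ethers (primary C1 and tertiary C12) through their benzylic oxocarbenium ions leaves silyl ethers, vinyl bromide and alkenes intact.

Step 22
Reactants: 31 (4R,5Z)-2-bromo-5-[(2S,3R)-2,3-bis(TBS-oxy)-7-hydroxyheptylidene]-4-hydroxy-4-[(2Z,5Z)-octa-2,5-dien-1-yl]cyclopent-2-en-1-one
Product: 33 (5R,6S,7Z,12R,14Z,17Z)-10-bromo-5,6-bis(TBS-oxy)-12-hydroxy-9-oxoprosta-7,10,14,17-tetraenoic acid, via aldehyde 32 (not isolated)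
Conditions: TEMPO (cat.), PhI(OAc)2, MeCN/H2O, rt
Reagents that add atoms: water, O
Why: Oxoammonium-mediated oxidation takes the only primary alcohol through the aldehyde hydrate to the acid, and the tertiary C12 alcohol cannot be oxidised.

Step 23
Reactants: 33 (5R,6S,7Z,12R,14Z,17Z)-10-bromo-5,6-bis(TBS-oxy)-12-hydroxy-9-oxoprosta-7,10,14,17-tetraenoic acid
Product: 34 methyl (5R,6S,7Z,12R,14Z,17Z)-10-bromo-5,6-bis(TBS-oxy)-12-hydroxy-9-oxoprosta-7,10,14,17-tetraenoate
Conditions: TMSCHN2, toluene/MeOH, 0 °C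
Reagents that add atoms: trimethylsilyldiazomethane, C[Si](C)(C)C=[N+]=[N-]
Why: O-Methylation of the carboxylic acid by the diazoalkane is fast under neutral conditions and should outrun any cycloaddition to the enones.

Step 24
Reactants: 34 methyl (5R,6S,7Z,12R,14Z,17Z)-10-bromo-5,6-bis(TBS-oxy)-12-hydroxy-9-oxoprosta-7,10,14,17-tetraenoate
Product: 35 methyl (5R,6S,7Z,12R,14Z,17Z)-10-bromo-5,6,12-trihydroxy-9-oxoprosta-7,10,14,17-tetraenoate
Conditions: HF·pyridine, pyridine, THF, 0 °C → rt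
Reagents that add atoms: none
Why: Buffered HF cleaves both secondary silyl ethers under weakly acidic conditions that should avoid base-induced decomposition of the bromodienone and keep lactonisation of the 5-hydroxy ester slow.

**Compound list**

1 | propargyl alcohol | C#CCO | starting material
2 | 1-bromopent-2-yne | CCC#CCBr | starting material
3 | octa-2,5-diyn-1-ol | CCC#CCC#CCO | intermediate
4 | (2Z,5Z)-octa-2,5-dien-1-ol | CC/C=C\C/C=C\CO | intermediate
5 | (2Z,5Z)-1-bromoocta-2,5-diene | CC/C=C\C/C=C\CBr | intermediate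
6 | (5Z,8Z)-undeca-5,8-dien-2-yn-1-ol | CC/C=C\C/C=C\CC#CCO | intermediate
7 | (5Z,8Z)-undeca-5,8-dien-2-ynal | CC/C=C\C/C=C\CC#CC=O | intermediate
8 | 4-methoxybenzyl alcohol | COc1ccc(CO)cc1 | starting material
9 | (2E,5Z,8Z)-3-(PMB-oxy)undeca-2,5,8-trienal | CC/C=C\C/C=C\C/C(OCc1ccc(OC)cc1)=C\C=O | intermediate
10 | 2-deoxy-L-ribose | OC[C@H](O)[C@H](O)CC=O | starting material
11 | methyl (2E,5R,6S)-5,6,7-trihydroxyhept-2-enoate | OC[C@H](O)[C@H](O)C/C=C/C(=O)OC | intermediate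
12 | methyl (2E,5R,6S)-5,6,7-tris(TBS-oxy)hept-2-enoate | CC(C)(C)[Si](C)(C)OC[C@H](O[Si](C)(C)C(C)(C)C)[C@H](O[Si](C)(C)C(C)(C)C)C/C=C/C(=O)OC | intermediate
13 | methyl (5R,6S)-5,6,7-tris(TBS-oxy)heptanoate | CC(C)(C)[Si](C)(C)OC[C@H](O[Si](C)(C)C(C)(C)C)[C@H](O[Si](C)(C)C(C)(C)C)CCCC(=O)OC | intermediate
14 | (5R,6S)-5,6,7-tris(TBS-oxy)heptan-1-ol | CC(C)(C)[Si](C)(C)OC[C@H](O[Si](C)(C)C(C)(C)C)[C@H](O[Si](C)(C)C(C)(C)C)CCCCO | intermediate
15 | (5R,6S)-5,6,7-tris(TBS-oxy)heptyl 4-methoxybenzyl ether | CC(C)(C)[Si](C)(C)OC[C@H](O[Si](C)(C)C(C)(C)C)[C@H](O[Si](C)(C)C(C)(C)C)CCCCOCc1ccc(OC)cc1 | intermediate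
16 | (2S,3R)-2,3-bis(TBS-oxy)-7-(PMB-oxy)heptan-1-ol | OC[C@H](O[Si](C)(C)C(C)(C)C)[C@H](O[Si](C)(C)C(C)(C)C)CCCCOCc1ccc(OC)cc1 | intermediate
17 | (2R,3R)-2,3-bis(TBS-oxy)-7-(PMB-oxy)heptanal | O=C[C@H](O[Si](C)(C)C(C)(C)C)[C@H](O[Si](C)(C)C(C)(C)C)CCCCOCc1ccc(OC)cc1 | intermediate
18 | (3S,4R)-3,4-bis(TBS-oxy)-8-(PMB-oxy)oct-1-yne | C#C[C@H](O[Si](C)(C)C(C)(C)C)[C@H](O[Si](C)(C)C(C)(C)C)CCCCOCc1ccc(OC)cc1 | intermediate
19 | lithium acetylide of 18 | [Li]C#C[C@H](O[Si](C)(C)C(C)(C)C)[C@H](O[Si](C)(C)C(C)(C)C)CCCCOCc1ccc(OC)cc1 | intermediate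
20 | lithium (4S,5R)-4,5-bis(TBS-oxy)-9-(PMB-oxy)non-2-yn-1-olate | [Li+].[O-]CC#C[C@H](O[Si](C)(C)C(C)(C)C)[C@H](O[Si](C)(C)C(C)(C)C)CCCCOCc1ccc(OC)cc1 | intermediate
21 | (4S,5R)-4,5-bis(TBS-oxy)-1-(methoxymethoxy)-9-(PMB-oxy)non-2-yne | COCOCC#C[C@H](O[Si](C)(C)C(C)(C)C)[C@H](O[Si](C)(C)C(C)(C)C)CCCCOCc1ccc(OC)cc1 | intermediate
22 | (aR,4S,5R)-4,5-bis(TBS-oxy)-1-(methoxymethoxy)-9-(PMB-oxy)nona-1,2-diene | [H]C(OCOC)=[C@@]=C([H])[C@H](O[Si](C)(C)C(C)(C)C)[C@H](O[Si](C)(C)C(C)(C)C)CCCCOCc1ccc(OC)cc1 | intermediate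
23 | 1-lithio derivative of 22 | [Li]C(OCOC)=[C@@]=C([H])[C@H](O[Si](C)(C)C(C)(C)C)[C@H](O[Si](C)(C)C(C)(C)C)CCCCOCc1ccc(OC)cc1 | intermediate
24 | lithium carbinolate from 23 and 9 (C10 alkoxide, both C10 epimers) | CC/C=C\C/C=C\C/C(OCc1ccc(OC)cc1)=C\C([O-])C(OCOC)=[C@@]=C([H])[C@H](O[Si](C)(C)C(C)(C)C)[C@H](O[Si](C)(C)C(C)(C)C)CCCCOCc1ccc(OC)cc1.[Li+] | intermediate
25 | C10 trifluoroacetate of the carbinol | CC/C=C\C/C=C\C/C(OCc1ccc(OC)cc1)=C\C(OC(=O)C(F)(F)F)C(OCOC)=[C@@]=C([H])[C@H](O[Si](C)(C)C(C)(C)C)[C@H](O[Si](C)(C)C(C)(C)C)CCCCOCc1ccc(OC)cc1 | intermediate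
26 | (4R,5Z)-5-[(2S,3R)-2,3-bis(TBS-oxy)-7-(PMB-oxy)heptylidene]-4-(PMB-oxy)-4-[(2Z,5Z)-octa-2,5-dien-1-yl]cyclopent-2-en-1-one | CC/C=C\C/C=C\C[C@@]1(OCc2ccc(OC)cc2)C=CC(=O)/C1=C\[C@H](O[Si](C)(C)C(C)(C)C)[C@H](O[Si](C)(C)C(C)(C)C)CCCCOCc1ccc(OC)cc1 | intermediate
27 | epoxy ketone (10,11-epoxide of 26) | CC/C=C\C/C=C\C[C@@]1(OCc2ccc(OC)cc2)C2OC2C(=O)/C1=C\[C@H](O[Si](C)(C)C(C)(C)C)[C@H](O[Si](C)(C)C(C)(C)C)CCCCOCc1ccc(OC)cc1 | intermediate
28 | bromohydrin (10-bromo-11-hydroxy ketone from 27) | CC/C=C\C/C=C\C[C@@]1(OCc2ccc(OC)cc2)C(O)C(Br)C(=O)/C1=C\[C@H](O[Si](C)(C)C(C)(C)C)[C@H](O[Si](C)(C)C(C)(C)C)CCCCOCc1ccc(OC)cc1 | intermediate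
29 | 11-mesylate of 28 | CC/C=C\C/C=C\C[C@@]1(OCc2ccc(OC)cc2)C(OS(C)(=O)=O)C(Br)C(=O)/C1=C\[C@H](O[Si](C)(C)C(C)(C)C)[C@H](O[Si](C)(C)C(C)(C)C)CCCCOCc1ccc(OC)cc1 | intermediate
30 | (4R,5Z)-2-bromo-5-[(2S,3R)-2,3-bis(TBS-oxy)-7-(PMB-oxy)heptylidene]-4-(PMB-oxy)-4-[(2Z,5Z)-octa-2,5-dien-1-yl]cyclopent-2-en-1-one | CC/C=C\C/C=C\C[C@@]1(OCc2ccc(OC)cc2)C=C(Br)C(=O)/C1=C\[C@H](O[Si](C)(C)C(C)(C)C)[C@H](O[Si](C)(C)C(C)(C)C)CCCCOCc1ccc(OC)cc1 | intermediate
31 | (4R,5Z)-2-bromo-5-[(2S,3R)-2,3-bis(TBS-oxy)-7-hydroxyheptylidene]-4-hydroxy-4-[(2Z,5Z)-octa-2,5-dien-1-yl]cyclopent-2-en-1-one | CC/C=C\C/C=C\C[C@@]1(O)C=C(Br)C(=O)/C1=C\[C@H](O[Si](C)(C)C(C)(C)C)[C@H](O[Si](C)(C)C(C)(C)C)CCCCO | intermediate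
32 | C1 aldehyde of 31 | CC/C=C\C/C=C\C[C@@]1(O)C=C(Br)C(=O)/C1=C\[C@H](O[Si](C)(C)C(C)(C)C)[C@H](O[Si](C)(C)C(C)(C)C)CCCC=O | intermediate
33 | (5R,6S,7Z,12R,14Z,17Z)-10-bromo-5,6-bis(TBS-oxy)-12-hydroxy-9-oxoprosta-7,10,14,17-tetraenoic acid | CC/C=C\C/C=C\C[C@@]1(O)C=C(Br)C(=O)/C1=C\[C@H](O[Si](C)(C)C(C)(C)C)[C@H](O[Si](C)(C)C(C)(C)C)CCCC(=O)O | intermediate
34 | methyl (5R,6S,7Z,12R,14Z,17Z)-10-bromo-5,6-bis(TBS-oxy)-12-hydroxy-9-oxoprosta-7,10,14,17-tetraenoate | CC/C=C\C/C=C\C[C@@]1(O)C=C(Br)C(=O)/C1=C\[C@H](O[Si](C)(C)C(C)(C)C)[C@H](O[Si](C)(C)C(C)(C)C)CCCC(=O)OC | intermediate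
35 | methyl (5R,6S,7Z,12R,14Z,17Z)-10-bromo-5,6,12-trihydroxy-9-oxoprosta-7,10,14,17-tetraenoate | CC/C=C\C/C=C\C[C@@]1(O)C=C(Br)C(=O)/C1=C\[C@H](O)[C@H](O)CCCC(=O)OC | target

**Step count**

Total: 24 steps. Longest linear sequence: 18 steps (steps 7–24, from 2-deoxy-L-ribose).

**Steps most likely to fail**

1. Step 17 (proposed new method). The alkoxy-stabilised cation may be diverted before it closes, by hydrolysis to the transposed enone or by loss of the PMB cation from the oxocarbenium oxygen. Rotation about C11–C12 before closure would erode the transfer of chirality to C12.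
   Fallback (known chemistry, from 5 and 17, back at 26): the ring is made first and the C7=C8 bond by aldol condensation. Commercial furfuryl alcohol is lithiated at C5 (n-BuLi, 2 equiv) and alkylated with bromide 5 to give {5-[(2Z,5Z)-octa-2,5-dien-1-yl]furan-2-yl}methanol F1. Piancatelli rearrangement (Dy(OTf)3 cat., MeCN/H2O, 80 °C) gives racemic 4-hydroxy-4-[(2Z,5Z)-octa-2,5-dien-1-yl]cyclopent-2-en-1-one F2. The tertiary alcohol is protected with 4-methoxybenzyl trichloroacetimidate and Sc(OTf)3 (cat.) to give the PMB ether F3. Its lithium enolate (LDA, THF, –78 °C) adds to aldehyde 17 to give the aldol adduct F4 as a diastereomer mixture. Mesylation and elimination (MsCl, Et3N, then DBU) form the alkylidene; chromatography isolates the 12R,7Z isomer, which is 26. Chirality transfer is given up: the C12 epimers are separated as diastereomers through the C5/C6 centres, and 7E material is recycled by photoisomerisation.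

2. Step 16. Reprotonation at C7 may show no facial preference, so that both allene axes form and the epimers co-elute or cannot be re-equilibrated cleanly.
   Fallback (from 21, back at 26): the isomerisation of 21 is run as in step 16, but the mixture of 22 and its axial epimer, the (aS,4S,5R)-allenyl MOM ether F5, is not separated and is taken through step 17 as it stands. The F5-derived material passes through the aS-series 1-lithioallene F6, the aS-series lithium carbinolate F7 and the aS-series carbinol trifluoroacetate F8, and closes from the opposite face of C8 to the 12-epi cyclopentenone F9 (C12 epimer of 26). F9 is a ring diastereomer of 26 and should separate on silica, so the separation is moved from the labile allene to the robust cyclopentenone.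

3. Step 18. The hydroperoxide may attack the exocyclic C7=C8 enone instead of C10=C11, or the base may scramble the 7Z alkene by reversible conjugate addition.
   Fallback (from 26, back at 30): bromine is brought in by thia-Michael addition, α-bromination and sulfoxide elimination. Thiophenol with catalytic Et3N adds at the endocyclic C11 of 26 to give the 11-phenylthio ketone F10. Soft enolisation (TMSOTf, Et3N; C10 is the only enolisable position) gives the trimethylsilyl enol ether F11, which N-bromosuccinimide brominates at C10 at –78 °C, far faster than it attacks isolated alkenes, to give the 10-bromo-11-phenylthio ketone F12. Oxidation at sulfur (NaIO4, MeOH/H2O) gives the 10-bromo-11-phenylsulfinyl ketone F13, whose thermal syn-elimination across C10–C11 gives 30.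

**Further compounds**

F1 | step 17 | {5-[(2Z,5Z)-octa-2,5-dien-1-yl]furan-2-yl}methanol | CC/C=C\C/C=C\Cc1ccc(CO)o1
F2 | step 17 | rac-4-hydroxy-4-[(2Z,5Z)-octa-2,5-dien-1-yl]cyclopent-2-en-1-one | CC/C=C\C/C=C\CC1(O)C=CC(=O)C1
F3 | step 17 | rac-4-(PMB-oxy)-4-[(2Z,5Z)-octa-2,5-dien-1-yl]cyclopent-2-en-1-one | CC/C=C\C/C=C\CC1(OCc2ccc(OC)cc2)C=CC(=O)C1
F4 | step 17 | aldol adduct of F3 and 17 (C7 carbinol, diastereomer mixture) | CC/C=C\C/C=C\CC1(OCc2ccc(OC)cc2)C=CC(=O)C1C(O)[C@H](O[Si](C)(C)C(C)(C)C)[C@H](O[Si](C)(C)C(C)(C)C)CCCCOCc1ccc(OC)cc1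
F5 | step 16 | (aS,4S,5R)-4,5-bis(TBS-oxy)-1-(methoxymethoxy)-9-(PMB-oxy)nona-1,2-diene (axial epimer of 22) | [H]C(OCOC)=[C@]=C([H])[C@H](O[Si](C)(C)C(C)(C)C)[C@H](O[Si](C)(C)C(C)(C)C)CCCCOCc1ccc(OC)cc1
F6 | step 16 | 1-lithio derivative of F5 | [Li]C(OCOC)=[C@]=C([H])[C@H](O[Si](C)(C)C(C)(C)C)[C@H](O[Si](C)(C)C(C)(C)C)CCCCOCc1ccc(OC)cc1
F7 | step 16 | lithium carbinolate from F6 and 9 | CC/C=C\C/C=C\C/C(OCc1ccc(OC)cc1)=C\C([O-])C(OCOC)=[C@]=C([H])[C@H](O[Si](C)(C)C(C)(C)C)[C@H](O[Si](C)(C)C(C)(C)C)CCCCOCc1ccc(OC)cc1.[Li+]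
F8 | step 16 | C10 trifluoroacetate of the aS-series carbinol | CC/C=C\C/C=C\C/C(OCc1ccc(OC)cc1)=C\C(OC(=O)C(F)(F)F)C(OCOC)=[C@]=C([H])[C@H](O[Si](C)(C)C(C)(C)C)[C@H](O[Si](C)(C)C(C)(C)C)CCCCOCc1ccc(OC)cc1
F9 | step 16 | 12-epi cyclopentenone (C12 epimer of 26) | CC/C=C\C/C=C\C[C@]1(OCc2ccc(OC)cc2)C=CC(=O)/C1=C\[C@H](O[Si](C)(C)C(C)(C)C)[C@H](O[Si](C)(C)C(C)(C)C)CCCCOCc1ccc(OC)cc1
F10 | step 18 | 11-phenylthio ketone from 26 | CC/C=C\C/C=C\C[C@@]1(OCc2ccc(OC)cc2)C(Sc2ccccc2)CC(=O)/C1=C\[C@H](O[Si](C)(C)C(C)(C)C)[C@H](O[Si](C)(C)C(C)(C)C)CCCCOCc1ccc(OC)cc1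
F11 | step 18 | trimethylsilyl enol ether of F10 (C9–C10) | CC/C=C\C/C=C\C[C@@]1(OCc2ccc(OC)cc2)C(Sc2ccccc2)C=C(O[Si](C)(C)C)/C1=C\[C@H](O[Si](C)(C)C(C)(C)C)[C@H](O[Si](C)(C)C(C)(C)C)CCCCOCc1ccc(OC)cc1
F12 | step 18 | 10-bromo-11-phenylthio ketone | CC/C=C\C/C=C\C[C@@]1(OCc2ccc(OC)cc2)C(Sc2ccccc2)C(Br)C(=O)/C1=C\[C@H](O[Si](C)(C)C(C)(C)C)[C@H](O[Si](C)(C)C(C)(C)C)CCCCOCc1ccc(OC)cc1
F13 | step 18 | 10-bromo-11-phenylsulfinyl ketone | CC/C=C\C/C=C\C[C@@]1(OCc2ccc(OC)cc2)C(S(=O)c2ccccc2)C(Br)C(=O)/C1=C\[C@H](O[Si](C)(C)C(C)(C)C)[C@H](O[Si](C)(C)C(C)(C)C)CCCCOCc1ccc(OC)cc1
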